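The tetrahydrofuran ring of the bicycle (O4–C5–C6–C6a–C3a in furo[3,2-b]furan-2-one numbering) is treated as a masked γ-lactone. With C3a at the acyl oxidation level, C6a is the carbinol carbon of lactic acid. The key step is a [3+2] lactone annulation: the lithium enolate of the cis tert-butyl dioxolanone of (R)-lactic acid opens an enantiopure 2,2-disubstituted epoxide at its CH2 (C6–C6a bond, quaternary C6a set anti to the tert-butyl group), and the tertiary oxygen then acylates itself on the dioxolanone carbonyl (O4–C3a bond), expelling pivalaldehyde. The precursor pair is a dioxolanone and an epoxide. A Wittig annulation and a hydrogenation then build the second lactone.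

Key step: step 5

Remark: compounds 1, 2, 5, 11, 12 and (triphenylphosphoranylidene)ketene are taken as commercial; positions in the bicycle are cited as O1, C2 (carbonyl), C3, C3a, O4, C5, C6, C6a.

Step 1
Reactants: 1 11-bromoundec-1-ene; 2 1-(benzyloxy)-4-iodobenzene
Product: 4 1-(benzyloxy)-4-(11-bromoundecyl)benzene, via alkylborane 3 (not isolated)
Conditions: 9-BBN, THF, 0 °C to rt; then 2, PdCl2(dppf) (3 mol%), AsPh3, Cs2CO3, DMF/H2O, rt
Reagents that add atoms: none
Why: Anti-Markovnikov hydroboration followed by B-alkyl Suzuki–Miyaura coupling should join the chain to the arene, because oxidative addition into the aryl iodide at rt is far faster than into the primary alkyl bromide; no stereocentre is formed.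

Step 2
Reactants: 4 1-(benzyloxy)-4-(11-bromoundecyl)benzene; 5 (R)-2-methylglycidol
Product: 8 (2S)-14-[4-(benzyloxy)phenyl]-2-methyltetradecane-1,2-diol, via Grignard reagent 6 (not isolated), via magnesium alkoxide 7 (not isolated)
Conditions: 4, Mg, THF, 40 °C; separately 5, i-PrMgCl (1.0 equiv), THF, −40 °C; combine, CuI (10 mol%), −40 °C to 0 °C; aq NH4Cl
Reagents that add atoms: none
Why: Copper-catalysed Grignard opening of a 2,2-disubstituted epoxide takes place by SN2 at the unsubstituted CH2, so the tertiary carbinol centre of 5 is carried over untouched, and masking the hydroxyl as its magnesium alkoxide saves the chain Grignard reagent.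

Step 3
Reactants: 8 (2S)-14-[4-(benzyloxy)phenyl]-2-methyltetradecane-1,2-diol
Product: 10 (2S)-2-{12-[4-(benzyloxy)phenyl]dodecyl}-2-methyloxirane, via primary tosylate 9 (not isolated)
Conditions: NaH (2.5 equiv), N-tosylimidazole (1.05 equiv), THF, 0 °C to rt
Reagents that add atoms: none
Why: Selective sulfonylation of the primary alkoxide followed by 3-exo-tet Williamson closure by the tertiary alkoxide should give the epoxide with retention, since no bond to the stereocentre is broken.

Step 4
Reactants: 11 (R)-lactic acid; 12 pivalaldehyde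
Product: 13 (2R,5R)-2-tert-butyl-5-methyl-1,3-dioxolan-4-one
Conditions: TsOH·H2O (cat.), H2SO4 (cat.), pentane, reflux, Dean–Stark trap; crystallisation from Et2O/pentane, −78 °C
Reagents that add atoms: none
Why: Acid-catalysed acetalisation with removal of water should favour the cis dioxolanone, which is freed from the trans isomer by low-temperature crystallisation, the lactate centre directing the new acetal centre.

Step 5
Reactants: 13 (2R,5R)-2-tert-butyl-5-methyl-1,3-dioxolan-4-one; 10 (2S)-2-{12-[4-(benzyloxy)phenyl]dodecyl}-2-methyloxirane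
Product: 16 (3S,5S)-5-{12-[4-(benzyloxy)phenyl]dodecyl}-3-hydroxy-3,5-dimethyloxolan-2-one, via lithium enolate 14 (not isolated), via hydroxy dioxolanone 15 (not isolated)
Conditions: 13 (2 equiv), LiN(i-Pr)2 (2 equiv), THF, −78 °C; then 10 (1 equiv), BF3·OEt2 (2 equiv), −78 °C; then 2 M HCl, −78 °C to rt
Reagents that add atoms: none
Why: Deprotonation of 13 gives the planar enolate 14, whose C-5 attacks the unsubstituted CH2 of the BF3-activated epoxide in an intermolecular SN2 opening; on acidification the tertiary hydroxyl of 15 attacks the acylal carbonyl and the tetrahedral intermediate collapses with loss of pivalaldehyde. The closest known reaction types are the alkylation of this dioxolanone enolate with self-regeneration of the stereocentre and the BF3-assisted opening of epoxides by lithium ester enolates that ends in γ-lactones. The one ring that closes, the γ-lactone that later is the tetrahydrofuran ring, forms by 5-exo-trig acyl substitution. The new quaternary centre C-3 is controlled by the acetal tert-butyl group, which blocks one face of the enolate so that the CH2 enters trans to it and takes the place of the former hydrogen (3S from (R)-lactic acid), while C-5 comes unchanged from the epoxide because its C–O bond is not broken. The step needs attack at the primary epoxide carbon and no ionisation at the tertiary one, which the low temperature, the preformed nucleophile and the shielding of the quaternary carbon should secure, and it needs facial selectivity, which the rigid dioxolanone envelope secures.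

Step 6
Reactants: 16 (3S,5S)-5-{12-[4-(benzyloxy)phenyl]dodecyl}-3-hydroxy-3,5-dimethyloxolan-2-one
Product: 18 (5S,6aS)-5-{12-[4-(benzyloxy)phenyl]dodecyl}-5,6a-dimethyl-6,6a-dihydrofuro[3,2-b]furan-2(5H)-one, via ester ylide 17 (not isolated)
Conditions: Ph3P=C=C=O (1.5 equiv), toluene, 110 °C
Reagents that add atoms: (triphenylphosphoranylidene)ketene, O=C=C=P(c1ccccc1)(c1ccccc1)c1ccccc1
Why: The tertiary hydroxyl adds across the C=C of the cumulated ylide to give ester ylide 17, and intramolecular Wittig olefination of the neighbouring lactone carbonyl closes the butenolide (the domino addition–Wittig tetronate synthesis known for α-hydroxy esters), leaving the ring O–C bond of step 5 intact and creating no stereocentre.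

Step 7
Reactants: 18 (5S,6aS)-5-{12-[4-(benzyloxy)phenyl]dodecyl}-5,6a-dimethyl-6,6a-dihydrofuro[3,2-b]furan-2(5H)-one
Product: 19 (3aS,5S,6aS)-5-[12-(4-hydroxyphenyl)dodecyl]-5,6a-dimethyltetrahydrofuro[3,2-b]furan-2(3H)-one (plakortone N)
Conditions: H2 (4 bar), 10% Pd/C, EtOAc, rt
Reagents that add atoms: none
Why: Heterogeneous syn-hydrogenation of the tetronate C=C should deliver hydrogen to C-3a from the face that carries the C-6a methyl group, opposite the tetrahydrofuran ring carbons and the only path to the strain-free cis-fused bicycle, so that C-3a is set as S by the adjacent quaternary centre, while the benzyl ether is hydrogenolysed under the same conditions.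

Compound list
1 | 11-bromoundec-1-ene | C=CCCCCCCCCCBr | starting material
2 | 1-(benzyloxy)-4-iodobenzene | Ic1ccc(OCc2ccccc2)cc1 | starting material
3 | 9-(11-bromoundecyl)-9-borabicyclo[3.3.1]nonane | BrCCCCCCCCCCCB1C2CCCC1CCC2 | intermediate
4 | 1-(benzyloxy)-4-(11-bromoundecyl)benzene | BrCCCCCCCCCCCc1ccc(OCc2ccccc2)cc1 | intermediate
5 | (R)-2-methylglycidol, (2R)-(2-methyloxiran-2-yl)methanol | C[C@@]1(CO)CO1 | starting material
6 | {11-[4-(benzyloxy)phenyl]undecyl}magnesium bromide | Br[Mg]CCCCCCCCCCCc1ccc(OCc2ccccc2)cc1 | intermediate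
7 | chloromagnesium (2R)-(2-methyloxiran-2-yl)methoxide | C[C@@]1(CO[Mg]Cl)CO1 | intermediate
8 | (2S)-14-[4-(benzyloxy)phenyl]-2-methyltetradecane-1,2-diol | C[C@@](O)(CO)CCCCCCCCCCCCc1ccc(OCc2ccccc2)cc1 | intermediate
9 | (2S)-14-[4-(benzyloxy)phenyl]-2-hydroxy-2-methyltetradecyl 4-methylbenzenesulfonate | C[C@@](O)(COS(=O)(=O)c1ccc(C)cc1)CCCCCCCCCCCCc1ccc(OCc2ccccc2)cc1 | intermediate
10 | (2S)-2-{12-[4-(benzyloxy)phenyl]dodecyl}-2-methyloxirane | C[C@]1(CCCCCCCCCCCCc2ccc(OCc3ccccc3)cc2)CO1 | intermediate
11 | (R)-lactic acid | C[C@@H](O)C(=O)O | starting material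
12 | pivalaldehyde | CC(C)(C)C=O | starting material
13 | (2R,5R)-2-tert-butyl-5-methyl-1,3-dioxolan-4-one | C[C@H]1O[C@@H](C(C)(C)C)OC1=O | intermediate
14 | lithium (2R)-2-tert-butyl-5-methyl-1,3-dioxol-4-olate | CC1=C(O[Li])O[C@H](C(C)(C)C)O1 | intermediate
15 | (2R,5S)-5-{(2S)-14-[4-(benzyloxy)phenyl]-2-hydroxy-2-methyltetradecyl}-2-tert-butyl-5-methyl-1,3-dioxolan-4-one | C[C@@]1(C[C@@](C)(O)CCCCCCCCCCCCc2ccc(OCc3ccccc3)cc2)O[C@@H](C(C)(C)C)OC1=O | intermediate
16 | (3S,5S)-5-{12-[4-(benzyloxy)phenyl]dodecyl}-3-hydroxy-3,5-dimethyloxolan-2-one | C[C@]1(CCCCCCCCCCCCc2ccc(OCc3ccccc3)cc2)C[C@](C)(O)C(=O)O1 | intermediate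
17 | (3S,5S)-5-{12-[4-(benzyloxy)phenyl]dodecyl}-3,5-dimethyl-2-oxooxolan-3-yl (triphenylphosphoranylidene)acetate | C[C@]1(CCCCCCCCCCCCc2ccc(OCc3ccccc3)cc2)C[C@](C)(OC(=O)C=P(c2ccccc2)(c2ccccc2)c2ccccc2)C(=O)O1 | intermediate
18 | (5S,6aS)-5-{12-[4-(benzyloxy)phenyl]dodecyl}-5,6a-dimethyl-6,6a-dihydrofuro[3,2-b]furan-2(5H)-one | C[C@]1(CCCCCCCCCCCCc2ccc(OCc3ccccc3)cc2)C[C@]2(C)OC(=O)C=C2O1 | intermediate
19 | (3aS,5S,6aS)-5-[12-(4-hydroxyphenyl)dodecyl]-5,6a-dimethyltetrahydrofuro[3,2-b]furan-2(3H)-one (plakortone N) | C[C@]1(CCCCCCCCCCCCc2ccc(O)cc2)C[C@]2(C)OC(=O)C[C@@H]2O1 | target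

Total step count: 7. Longest linear sequence: 6 steps (1, 2, 3, 5, 6, 7).

Steps most likely to fail

Step 5. The Lewis acid may ionise the epoxide at its tertiary carbon, giving hydride shift to an aldehyde or attack at the wrong terminus with loss of the C-5 configuration. Alternatively, bond formation between two hindered centres may be slower than decomposition of the enolate. The fallback reverses the polarity of the C–C bond formation and sets out from 10. LiI and AcOH in THF should open the epoxide at CH2 to the iodohydrin F1. Deprotonation with n-BuLi and iodine–lithium exchange with t-BuLi (2 equiv) in Et2O/pentane at −78 °C should give the β-lithio alkoxide F2. This is added at −78 °C to (1R,2S,5R)-8-phenylmenthyl pyruvate F3, made from commercial (−)-8-phenylmenthol and pyruvic acid with DCC and DMAP. Addition to the ketone, on the face left open by the phenyl group of the auxiliary, should give the dihydroxy ester F4 as its dialkoxide. On warming to rt its tertiary alkoxide should lactonise with release of the auxiliary, and the route is rejoined at 16.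

Step 6. Addition of the hindered tertiary hydroxyl to the cumulated ylide may be slower than self-condensation of the ylide. The fallback builds the ester ylide stepwise and sets out from 16. Acylation with bromoacetyl bromide (pyridine, DMAP, CH2Cl2, 0 °C) should give the bromoacetate F5. PPh3 in MeCN should give the phosphonium bromide F6. NaN(SiMe3)2 in THF/toluene, 0 °C to 80 °C, should liberate ylide 17, which closes to 18 by the same intramolecular Wittig reaction.

Step 7. The allylic tertiary C–O bond of the butenolide may be hydrogenolysed before the hindered vinylogous carbonate is saturated, or the alkene may resist reduction. The fallback avoids the tetronate and sets out from 16. Reduction with i-Bu2AlH in CH2Cl2 at −78 °C should give the lactol F7. Wittig olefination with Ph3P=CHCO2Et in toluene at 80 °C should give the hydroxy enoate F8. With a catalytic amount of DBU, F8 should undergo reversible 5-exo-trig oxa-Michael addition, and only the cis adduct can lactonise, giving the benzyl-protected bicycle F9. In this detour the ring O–C3a bond is opened and re-formed. Hydrogenolysis (H2, 1 bar, 10% Pd/C, EtOAc), now without an allylic C–O bond, comes back to the route at 19.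

Further compounds
F1 | step 5 | (2S)-14-[4-(benzyloxy)phenyl]-1-iodo-2-methyltetradecan-2-ol | C[C@@](O)(CI)CCCCCCCCCCCCc1ccc(OCc2ccccc2)cc1
F2 | step 5 | lithium (2R)-14-[4-(benzyloxy)phenyl]-1-lithio-2-methyltetradecan-2-olate | C[C@@](O[Li])(C[Li])CCCCCCCCCCCCc1ccc(OCc2ccccc2)cc1
F3 | step 5 | (1R,2S,5R)-8-phenylmenthyl pyruvate | CC(=O)C(=O)O[C@@H]1C[C@H](C)CC[C@H]1C(C)(C)c1ccccc1
F4 | step 5 | (1R,2S,5R)-8-phenylmenthyl (2S,4S)-16-[4-(benzyloxy)phenyl]-2,4-dihydroxy-2,4-dimethylhexadecanoate | C[C@](O)(CCCCCCCCCCCCc1ccc(OCc2ccccc2)cc1)C[C@](C)(O)C(=O)O[C@@H]1C[C@H](C)CC[C@H]1C(C)(C)c1ccccc1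
F5 | step 6 | (3S,5S)-5-{12-[4-(benzyloxy)phenyl]dodecyl}-3,5-dimethyl-2-oxooxolan-3-yl bromoacetate | C[C@]1(CCCCCCCCCCCCc2ccc(OCc3ccccc3)cc2)C[C@](C)(OC(=O)CBr)C(=O)O1
F6 | step 6 | [2-({(3S,5S)-5-{12-[4-(benzyloxy)phenyl]dodecyl}-3,5-dimethyl-2-oxooxolan-3-yl}oxy)-2-oxoethyl]triphenylphosphonium bromide | C[C@]1(CCCCCCCCCCCCc2ccc(OCc3ccccc3)cc2)C[C@](C)(OC(=O)C[P+](c2ccccc2)(c2ccccc2)c2ccccc2)C(=O)O1.[Br-]
F7 | step 7 | (3S,5S)-5-{12-[4-(benzyloxy)phenyl]dodecyl}-3,5-dimethyloxolane-2,3-diol (anomer mixture) | C[C@]1(CCCCCCCCCCCCc2ccc(OCc3ccccc3)cc2)C[C@](C)(O)C(O)O1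
F8 | step 7 | ethyl (2E,4S,6S)-18-[4-(benzyloxy)phenyl]-4,6-dihydroxy-4,6-dimethyloctadec-2-enoate | C[C@](O)(CCCCCCCCCCCCc1ccc(OCc2ccccc2)cc1)C[C@](C)(O)/C=C/C(=O)OCC
F9 | step 7 | (3aS,5S,6aS)-5-{12-[4-(benzyloxy)phenyl]dodecyl}-5,6a-dimethyltetrahydrofuro[3,2-b]furan-2(3H)-one | C[C@]1(CCCCCCCCCCCCc2ccc(OCc3ccccc3)cc2)C[C@]2(C)OC(=O)C[C@@H]2O1
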